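I decide to count chains before I count L, and to ask what would have to be true for amber to catch teal.

| flask | L | G | Q | remark | time |
|---|---|---|---|---|---|
| maple | 4 mM | 0.13 mM | 18 µM | run made earlier |  |
| oak | 11 mM | 0.13 mM | 18 µM | run made earlier |  |
| ash | 23 mM | 0.13 mM | 18 µM | run made earlier |  |
| teal | 20 mM | 0.13 mM | 18 µM |  | 2.0 h |
| amber | 5.0 mM | 0.13 mM | 18 µM |  | 2.0 h |

| run | time / min | E / % | L / % |
|---|---|---|---|
| maple | 6.00 | 0.2 | 98.5 |
| maple | 12.0 | 2.1 | 95.9 |
| maple | 25.0 | 4.5 | 90.8 |
| maple | 40.0 | 10.1 | 82.6 |
| maple | 80.0 | 30.4 | 58.7 |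
| oak | 8.00 | 1.0 | 97.2 |
| oak | 20.0 | 7.1 | 89.2 |
| oak | 40.0 | 21.9 | 71.8 |
| oak | 60.0 | 36.1 | 55.5 |
| oak | 80.0 | 49.0 | 41.8 |
| ash | 6.00 | 1.8 | 97.3 |
| ash | 12.0 | 4.9 | 92.8 |
| ash | 25.0 | 17.3 | 78.0 |
| ash | 40.0 | 32.1 | 62.3 |
| ash | 80.0 | 60.6 | 30.0 |

(scatter of a reading: 0.3 percentage points)

- the average divides the monomer in chains by the number of chains begun, living and dead together
- the earlier runs were read with a standard deviation of 0.3 percentage points
- the earlier runs do not show the number of chains; that part of a forecast is a guess

- which of the two ends with the longer chains by the average number of monomer units in a chain (chains begun, living or dead) ("neither" if they lie within 10%) (teal / amber / neither)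
- average number of monomer units in a chain (chains begun, living or dead) at the end, teal
- average number of monomer units in a chain (chains begun, living or dead) at the end, amber

Length is the L built into E divided by the chains begun. Teal is charged with 4.00 times amber's L, and at 80.0 min maple and ash, my stand-ins for amber and teal, read E at 30.4% and 60.6%. So for "neither", amber would need about 0.125 of teal's chains.

Chains aren't read, so I use L's first-order slope as a rough stand-in for them, although L + E reads 89.1% in maple at 80.0 min, so part of the fall of L is not growth. Between 40.0 min and 80.0 min L falls at 0.00854 min⁻¹ in maple and 0.0183 min⁻¹ in ash. That slope is no clean pseudo-first-order constant, because maple's read 0.00631 min⁻¹ one stretch earlier. The ratio of slopes, 0.467, is therefore a rough reading of maple's chains against ash's, and it stands above what amber would need. I say teal, by a factor near 3.74.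

I also suppose that each Q removes one G. That leaves the live charge, the G charged minus the Q charged, [G] − [Q]: 0.112 mM. Chains can't exceed it, so E divided by it is a floor on length. With ash's last E, teal's floor is 108.

The forecast says teal, with 120 for teal and 31 for amber, and warns: “Chain count is assumed, not measured”.

The flask gives 141 for teal and 38.9 for amber, so teal ends longer. In teal at 2.00 h, Q stands at 0% and J at 0.0180 mM, while X, at 0.105 mM, lies below the live charge. Teal's actual E of 74.0% puts the floor at 132, under the computed length but above the forecast's figure.

    L + X → E + X, rate k1*[X]*[L] (k = 2.70 M⁻¹ s⁻¹)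
    L + G → X + E (k = 0.0370 M⁻¹ s⁻¹)
    L → Z (k = 2.90 × 10⁻⁵ s⁻¹)
    G + Q → J (k = 4200 M⁻¹ s⁻¹)

Now take a neighbour flask, the same as teal but with 0.052 mM of G. Its live charge is 0.0340 mM, and its E of 36.7% gives 216. The computed length is 220.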